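## The problem

The locants used throughout are these: ring A is C1–C2–C3–C4–C5–C9 with ketones at C2, C4 and C9; C6, C7 and C8 complete ring B; C1'–C2' is the two-carbon bridge from C7 to C3; C3' is the dimethyl carbon on C2'; C1''–C3'' are the carbons of the prenyl group on C3.

The target is a caged polyprenylated acylphloroglucinol whose three quaternary ring A carbons carry the benzoyl group (C1) and two prenyl-derived chains (C3, C5), and C7 caps ring A through three legs: C8(Me)2 to C1 and C6H2 to C5 close ring B, and C1'H2–C2'H to C3 turns the bicyclo[3.3.1]nonane into a homoadamantane. A 1,2-dioxepane (C3, C2', C3'Me2, O, O, C2'', C1'') is fused on the C3–C2' bond, and C2'' carries a 2-hydroperoxypropan-2-yl group. Of the six stereocentres, C1, C3, C5 and C7 are locked to one another by the cage, so only the sense of the cage relative to C2' and the configuration of C2'' have to be controlled; C2' can steer the cage if it is in place when the cage closes, and the finished cage can steer C2''. The two O–O bonds do not survive reducing agents, phosphines, strong base or heat; the non-enolisable triketone is open to retro-Claisen cleavage by alkoxides; the prenyl alkenes do not tolerate strong acid or unselective radicals. The peroxides therefore have to come last and the cage has to be built without strong acid. The feature that invites a short synthesis is that C1, C3 and C5 are the three nucleophilic carbons of a 3,5-diprenylated benzoylphloroglucinol, while the tripod around C7 is a ten-carbon unit that carries three electrophilic sites once a ketone is placed at C1': an allylic halide carbon C6, an enone β-carbon C8, and an epoxide carbon C2' whose partner is the future C3' carbinol carbon.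

## Retrosynthesis

**Peroxides (25 ← 24 ← 23).** The O–Si bond of silyl peroxide 24 and then C3'–O, O–C2'' and C3''–O are cut, which leads to the isopropenyl/prenyl diene 23 and two molecules of O2. This is preferred to any earlier introduction of a peroxide, because no O–O bond would survive the stannane, borohydride or amide base used before. Precursor 23 has no peroxide, no C2'' stereocentre and one ring fewer. The forward reaction must start at the 1,1-disubstituted alkene in the presence of two trisubstituted ones, close a seven-membered ring by a peroxyl radical before that radical is reduced, and set C2''.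

**Adjustment of the bridge (23 ← 22 ← 21 ← 20 ← 19).** The isopropenyl group is traced to the C3' carbinol of 22 and the C1' methylene to the C1' ketone of 19, through alcohol 20 and thionocarbonate 21. The ketone is kept up to 19 because it is what makes C6, C8 and C2' electrophilic in the cage-forming step. It is removed before the dehydration, since a β-hydroxy ketone would dehydrate into conjugation and destroy C2'. The forward sequence must tell the C1' ketone from four other ketones; the neighbouring C3' hydroxyl is used for this.

**Cage (19 ← 5 + 16).** C5–C6, C1–C8 and C3–C2' are cut together. Cutting only one or two of them leaves a bicyclic precursor that carries most of the stereocentres and needs a long stepwise preparation (Alternatives 2 and 3). The triple cut leads to the flat, achiral phloroglucinol 5 and the ten-carbon epoxy enone 16 with a single stereocentre. The forward reaction asks for three things.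
- C-alkylation of a prenyl-bearing carbon at C6. Bromide is chosen as the leaving group at C6: an acetate could leave only after conjugate addition to C8, which would tie a prenyl-bearing carbon to C8, whereas a primary allylic bromide is displaced directly.
- Conjugate addition of the benzoyl-bearing carbon C1 to the hindered C8.
- Opening of the epoxide at C2' by C3 with inversion.

**Epoxy enone (16 ← 15 ← 14 ← 12 + 8; 8 ← 7 ← 6; 12 ← 11 ← 9).** The C7–C1' bond is cut to the 2-lithioallyl alkoxide 13 (from bromo alcohol 12) and epoxy aldehyde 8. This places the stereocentre in a small fragment that a Sharpless epoxidation of prenol 6 delivers reliably. The alternatives were enantioselective nucleophilic epoxidation of a β,β-dimethyl dienone and hydroxymethylation of a β,β-disubstituted enone; neither is a dependable reaction. Diol 14 is brominated at the primary hydroxyl (15) and oxidised (16). Bromo alcohol 12 comes from prenal 9 by α-bromination (11) and reduction.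

**Nucleophile (5 ← 3 ← 1 + 2; 4).** The two C-prenyl bonds and the aryl ketone bond are cut to phloroglucinol 1, benzoyl chloride 2 and two equivalents of prenyl bromide 4. Both forward reactions are standard for this class, and over-prenylation is the only selectivity issue.

## Roads not taken

**Alternative 1:** The cut is that of the three C–O bonds of the peroxide part, and the forward key step is the cobalt-mediated dioxygen cascade that turns 23 into the triethylsilyl peroxide A1. Its merits are real: both peroxide functions and the dioxepane arise from O2 in one neutral operation at the very end. In this respect it is better than any stepwise peroxide construction, and the chosen plan adopts it unchanged as step 15 (A1 is 24). As the centre of a plan it is weak, because it presupposes the complete homoadamantane with C2' in place and says nothing about the C1–C8 and C3–C2' bonds. A plan built around it would still have to make the cage stepwise, which is where most steps would go.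

**Alternative 2:** The cut is the C1'=C2' bond. In keto aldehyde A3, a type A bicyclo[3.3.1]nonane with an axial C7 formyl group and a C3 acetonyl group, the acetonyl methylene C2' condenses with the aldehyde to give the homoadamantene methyl enone A2. The aldol condensation is dependable. There is no C1' ketone to remove, and A2 reaches 23 by conjugate reduction and methylenation, which is shorter than the four adjustment steps of the chosen plan. Against this stand three points. A3 has quaternary C1 (benzoyl next to C8) and quaternary C3 with two different chains of defined configuration, so its preparation is long. C2' has to be set afterwards by protonation or hydride delivery at an enone in the presence of two prenyl groups. The absolute configuration needs its own source. The chosen plan sets C2' from an enantiopure epoxide and forms the whole cage from two simple components, but it pays with an unprecedented cascade where Alternative 2 uses a proven ring closure.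

**Alternative 3:** The cut is the C1–C8 bond. Acid protonates the C7 isopropenyl group of the bicyclo[4.3.1]decane A5, and the enol carbon C1 captures the C8 cation to give the cage acetate A4. This uses the polarity in which the acyl-bearing carbon is known to form bonds, and it attacks the most congested bond with a strong electrophile. A4 also lacks the C1' ketone and reaches 23 in two steps. On the bond that is hardest to make, this road has the better precedent. Its weak points are chemoselectivity and length. The two prenyl groups are at least as basic as the isopropenyl group and lead to chromane formation and other cyclisations. The tertiary acetate ionises under the same acid. A5 requires a seven-membered ring built across C3 and C5 with stereocentres at C7 and C2'. The chosen plan sets against this its convergence, the absence of acid, and control of C2' by an SN2 inversion.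

Key step: step 10

Assumption: the target is taken exactly as drawn, with the free hydroperoxide and (2''S) configuration; the leaving group at C6 of the enone partner is bromide, for the reason given in the retrosynthesis.

## Route

Step 1
Reactants: 1 phloroglucinol; 2 benzoyl chloride
Product: 3 2,4,6-trihydroxybenzophenone
Conditions: AlCl3, nitrobenzene, 80 °C; then aq HCl
Reagents that add atoms: none
Why: Friedel–Crafts acylation of the very electron-rich ring; the aluminium-chelated ketone is deactivated towards a second acylation and any aryl ester rearranges under the same conditions (Fries).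

Step 2
Reactants: 3 2,4,6-trihydroxybenzophenone; 4 prenyl bromide
Product: 5 3,5-diprenyl-2,4,6-trihydroxybenzophenone
Conditions: prenyl bromide (2.2 equiv in all), 5% aq KOH, 0 °C
Reagents that add atoms: prenyl bromide (second equivalent of 4) CC(C)=CCBr
Why: Twofold C-alkylation of the phloroglucinol phenolate in water, one prenyl bromide at each of the two free ring positions; geminal over-alkylation is the known side reaction and is limited by temperature and stoichiometry.

Step 3
Reactants: 6 prenol
Product: 7 (S)-(3,3-dimethyloxiran-2-yl)methanol
Conditions: Ti(OiPr)4 (cat.), L-(+)-diisopropyl tartrate, t-BuOOH, 4 Å molecular sieves, CH2Cl2, −20 °C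
Reagents that add atoms: tert-butyl hydroperoxide CC(C)(C)OO
Why: Sharpless asymmetric epoxidation; the L-(+)-tartrate delivers oxygen to the face that gives the (S)-epoxy alcohol, the only stereocentre of the route set by a chiral reagent.

Step 4
Reactants: 7 (S)-(3,3-dimethyloxiran-2-yl)methanol
Product: 8 (R)-3,3-dimethyloxirane-2-carbaldehyde
Conditions: (COCl)2, DMSO, Et3N, CH2Cl2, −78 °C
Reagents that add atoms: none
Why: Swern oxidation; at low temperature and without water the epoxide C–H is not epimerised, and the volatile aldehyde is used as a dried solution (the descriptor changes only because the substituent priorities change).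

Step 5
Reactants: 9 3-methylbut-2-enal
Product: 11 2-bromo-3-methylbut-2-enal, via 2,3-dibromo-3-methylbutanal 10 (not isolated)
Conditions: Br2, CH2Cl2, 0 °C; then Et3N
Reagents that add atoms: bromine BrBr
Why: α-bromination of an enal by bromine addition and E1cB loss of HBr; only the α-hydrogen is acidic, so the alkene returns between C2 and C3.

Step 6
Reactants: 11 2-bromo-3-methylbut-2-enal
Product: 12 2-bromo-3-methylbut-2-en-1-ol
Conditions: NaBH4, MeOH, 0 °C
Reagents that add atoms: none
Why: 1,2-reduction of the aldehyde by borohydride; conjugate reduction does not compete at a β,β-disubstituted α-bromo enal.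

Step 7
Reactants: 12 2-bromo-3-methylbut-2-en-1-ol; 8 (R)-3,3-dimethyloxirane-2-carbaldehyde
Product: 14 2-[[(2S)-3,3-dimethyloxiran-2-yl](hydroxy)methyl]-3-methylbut-2-en-1-ol (both carbinol epimers), via dilithio alkoxide 13 (not isolated)
Conditions: t-BuLi (3 equiv), Et2O, −78 °C; then 8; AcOH, −78 °C
Reagents that add atoms: none
Why: O-deprotonation and bromine–lithium exchange give the 2-lithioallyl alkoxide, which adds to the aldehyde much faster than it opens the epoxide at −78 °C; the new carbinol centre is removed in step 9 and the cold acid quench prevents Payne rearrangement.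

Step 8
Reactants: 14 epoxy diol
Product: 15 2-(bromomethyl)-1-[(2S)-3,3-dimethyloxiran-2-yl]-3-methylbut-2-en-1-ol (both carbinol epimers)
Conditions: CBr4, PPh3, CH2Cl2, −30 → 0 °C
Reagents that add atoms: carbon tetrabromide BrC(Br)(Br)Br
Why: Appel reaction; the primary allylic hydroxyl reacts far faster than the secondary one, which is flanked by a tetrasubstituted alkene carbon and the epoxide, and the neutral medium leaves the epoxide intact.

Step 9
Reactants: 15 bromo alcohol
Product: 16 2-(bromomethyl)-1-[(2R)-3,3-dimethyloxiran-2-yl]-3-methylbut-2-en-1-one
Conditions: Dess–Martin periodinane, NaHCO3, CH2Cl2, 0 → 23 °C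
Reagents that add atoms: none
Why: Dess–Martin oxidation of the secondary allylic alcohol under buffered conditions; the allylic bromide and epoxide are inert, the epoxide centre is untouched, and 16 is used at once.

Step 10
Reactants: 5 3,5-diprenyl-2,4,6-trihydroxybenzophenone; 16 bromomethyl epoxy enone
Product: 19 (1R,3R,5S,7S,2'S)-1-benzoyl-2'-(2-hydroxypropan-2-yl)-8,8-dimethyl-3,5-diprenylhomoadamantane-2,4,9,1'-tetraone, via C5-allylated triketone enolate 17 (not isolated), via bicyclic epoxy ketone 18 (not isolated)
Conditions: LiN(SiMe3)2 (2.2 equiv), toluene–THF, −78 → 0 °C; then 40 °C; AcOH, 0 °C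
Reagents that add atoms: none
Why: Proposed new method: the dilithium salt of 5 is C-alkylated at a prenyl-bearing carbon by direct SN2 displacement of the primary allylic bromide (C5–C6, enolate 17); the benzoyl-bearing carbon C1 then adds to the β,β-dimethyl enone carbon C8 and closes ring B (6-endo-trig conjugate addition), proton transfer from the C2/C4 enol to C7 gives 18 as its C3 enolate, and C3 opens the epoxide at C2' with inversion, closing the seven-membered ring and the cage (7-exo-tet). The closest known reaction type is the alkylative dearomatisation–annulation of acylphloroglucinols with α-(acyloxymethyl) enals (Michael addition, elimination, Michael addition, aldol closure); new are the ketone-conjugated tetrasubstituted acceptor and the epoxide as third electrophile. The step needs C1 and not C3 to end on C8: both conjugate additions are reversible, but only the C1 adduct leaves the β-diketone carbon C3, a competent SN2 nucleophile, under the axial C7 side chain, whereas the C3 adduct leaves the lithium-chelated benzoyl triketone carbon, a poor one, so the irreversible epoxide opening should drain the equilibrium through 18. It needs carbon and not oxygen attack on the epoxide, which the perpendicular approach of C3 to the axial chain favours, and attack at C2' and not C3', which the fully substituted C3' and the adjacent ketone secure. C2' is set by inversion of the (R)-epoxide. C1, C3, C5 and C7 are fixed relative to one another by the cage, and their sense relative to C2' is chosen in the epoxide opening, where the closure that places C3' over C4, away from the benzoyl group, is expected to be the faster one. The C5 epimers of 17 and 18 that cannot close in this way return through retro-Michael cleavage at C6 or C8 from the C7 enolate, and C7 itself reaches the axial ketone through the same enolate.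

Step 11
Reactants: 19 cage tetraketone carbinol
Product: 20 (1R,3R,5S,7S,1'R,2'R)-1-benzoyl-1'-hydroxy-2'-(2-hydroxypropan-2-yl)-8,8-dimethyl-3,5-diprenylhomoadamantane-2,4,9-trione
Conditions: Me4NBH(OAc)3, MeCN–AcOH (1:1), −30 → 0 °C
Reagents that add atoms: none
Why: Hydroxyl-directed triacetoxyborohydride reduction (Evans–Saksena type): the reagent reduces a ketone only after binding to a hydroxyl in the β-position, so only C1' reacts and the four other ketones remain. Hydride arrives on the face syn to the carbinol side chain and gives the (1'R) alcohol trans to it, a centre that is removed in step 13.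

Step 12
Reactants: 20 cage diol
Product: 21 O-phenyl thionocarbonate of 20 at the C1' hydroxyl
Conditions: PhOC(S)Cl, pyridine, DMAP (cat.), CH2Cl2, 0 → 23 °C
Reagents that add atoms: O-phenyl chlorothionoformate S=C(Cl)Oc1ccccc1
Why: O-thioacylation of the secondary alcohol, the first stage of the Barton–McCombie sequence, without any alkoxide; the tertiary hydroxyl does not react and its trans position on the rigid bridge disfavours closure to a cyclic thionocarbonate.

Step 13
Reactants: 21 thionocarbonate
Product: 22 (1R,3R,5S,7S,2'S)-1-benzoyl-2'-(2-hydroxypropan-2-yl)-8,8-dimethyl-3,5-diprenylhomoadamantane-2,4,9-trione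
Conditions: Bu3SnH, AIBN (cat.), toluene, 90 °C
Reagents that add atoms: none
Why: Barton–McCombie deoxygenation; the secondary C1' radical is reduced by the stannane, and cyclisation onto the prenyl groups is excluded because each exo chain is held anti to the cage bond that leads to C1'. C1' becomes a methylene and C2' and C7 are not affected.

Step 14
Reactants: 22 cage carbinol
Product: 23 (1R,3R,5S,7S,2'R)-1-benzoyl-8,8-dimethyl-3,5-diprenyl-2'-(prop-1-en-2-yl)homoadamantane-2,4,9-trione
Conditions: Burgess reagent (MeO2CN–SO2NEt3 inner salt), toluene, 60 °C
Reagents that add atoms: none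
Why: Burgess dehydration by syn elimination of the sulfamate ester: six methyl hydrogens compete with one hindered C2'–H, and the tetrasubstituted alkene would eclipse the substituents of quaternary C3, so the isopropenyl isomer is expected. C2' is untouched (its descriptor changes by priority only).

Step 15
Reactants: 23 isopropenyl cage
Product: 24 triethylsilyl peroxide of the target, (1R,3R,5S,7S,2'S,2''S)
Conditions: Co(acac)2 (cat.), Et3SiH, O2 (1 atm), 1,2-dichloroethane, 23 °C
Reagents that add atoms: dioxygen (two molecules) O=O; triethylsilane CC[SiH](CC)CC
Why: Mukaiyama–Isayama hydroperoxysilylation extended by a peroxyl radical cyclisation, the diene peroxidation cascade: hydrogen atom transfer from the cobalt hydride (divalent cobalt precatalyst) goes to the 1,1-disubstituted alkene before the trisubstituted ones, the tertiary C3' radical captures O2, the peroxyl radical adds 7-exo-trig to C2'' of the C3 prenyl group, and the tertiary C3'' radical captures a second O2 and is silylated. C2'' is set by the cage: the chain closes on the C4 side of the bridge with the C3'' group pseudo-equatorial, which is expected to give the (2''S) epimer.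

Step 16
Reactants: 24 triethylsilyl peroxide
Product: 25 target hydroperoxide CNP0215795.1, (1R,3R,5S,7S,2'S,2''S)
Conditions: HCl (cat.), MeOH, 0 °C
Reagents that add atoms: none
Why: Acid-catalysed methanolysis of the peroxide O–Si bond; the O–O bonds, the ketones and the remaining prenyl group are inert to a trace of HCl in methanol at 0 °C and no stereocentre is involved.

## Compound list

1 | phloroglucinol | Oc1cc(O)cc(O)c1 | starting material
2 | benzoyl chloride | O=C(Cl)c1ccccc1 | starting material
3 | 2,4,6-trihydroxybenzophenone | O=C(c1ccccc1)c1c(O)cc(O)cc1O | intermediate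
4 | prenyl bromide (1-bromo-3-methylbut-2-ene) | CC(C)=CCBr | starting material
5 | 3,5-diprenyl-2,4,6-trihydroxybenzophenone | CC(C)=CCc1c(O)c(CC=C(C)C)c(O)c(C(=O)c2ccccc2)c1O | intermediate
6 | prenol (3-methylbut-2-en-1-ol) | CC(C)=CCO | starting material
7 | (S)-(3,3-dimethyloxiran-2-yl)methanol | OC[C@@H]1OC1(C)C | intermediate
8 | (R)-3,3-dimethyloxirane-2-carbaldehyde | O=C[C@@H]1OC1(C)C | intermediate
9 | 3-methylbut-2-enal (prenal) | CC(C)=CC=O | starting material
10 | 2,3-dibromo-3-methylbutanal | CC(C)(Br)C(Br)C=O | intermediate (not isolated)
11 | 2-bromo-3-methylbut-2-enal | CC(C)=C(Br)C=O | intermediate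
12 | 2-bromo-3-methylbut-2-en-1-ol | CC(C)=C(Br)CO | intermediate
13 | lithium 2-lithio-3-methylbut-2-en-1-olate | [Li]OCC([Li])=C(C)C | intermediate (not isolated)
14 | 2-[[(2S)-3,3-dimethyloxiran-2-yl](hydroxy)methyl]-3-methylbut-2-en-1-ol, both carbinol epimers | CC(C)=C(CO)C(O)[C@@H]1OC1(C)C | intermediate
15 | 2-(bromomethyl)-1-[(2S)-3,3-dimethyloxiran-2-yl]-3-methylbut-2-en-1-ol, both carbinol epimers | CC(C)=C(CBr)C(O)[C@@H]1OC1(C)C | intermediate
16 | 2-(bromomethyl)-1-[(2R)-3,3-dimethyloxiran-2-yl]-3-methylbut-2-en-1-one | CC(C)=C(CBr)C(=O)[C@@H]1OC1(C)C | intermediate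
17 | C5-allylated dearomatised triketone (present as lithium enolate, drawn as enol; both C5 epimers; epoxide R) | O=C1C(C(=O)c2ccccc2)=C(O)C(CC=C(C)C)=C(O)C1(CC=C(C)C)CC(=C(C)C)C(=O)[C@@H]1OC1(C)C | intermediate (not isolated)
18 | (1R,5S,7S)-1-benzoyl-7-[(2R)-3,3-dimethyloxirane-2-carbonyl]-4-hydroxy-8,8-dimethyl-3,5-diprenylbicyclo[3.3.1]non-3-ene-2,9-dione (acyl group axial on C7; present as C3 enolate) | CC(C)=CC[C@]12C[C@H](C(=O)[C@@H]3OC3(C)C)C(C)(C)[C@@](C(=O)c3ccccc3)(C2=O)C(O)=C(CC=C(C)C)C1=O | intermediate (not isolated)
19 | (1R,3R,5S,7S,2'S)-1-benzoyl-2'-(2-hydroxypropan-2-yl)-8,8-dimethyl-3,5-diprenylhomoadamantane-2,4,9,1'-tetraone (locants of the first section) | CC(C)=CC[C@]12C[C@@H]3C(=O)[C@H](C(C)(C)O)[C@](CC=C(C)C)(C1=O)C(=O)[C@](C(=O)c1ccccc1)(C2=O)C3(C)C | intermediate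
20 | (1R,3R,5S,7S,1'R,2'R)-1'-hydroxy analogue of 19 (C1' hydroxyl trans to the hydroxyisopropyl group) | CC(C)=CC[C@]12C[C@@H]3[C@@H](O)[C@H](C(C)(C)O)[C@](CC=C(C)C)(C1=O)C(=O)[C@](C(=O)c1ccccc1)(C2=O)C3(C)C | intermediate
21 | O-phenyl thionocarbonate of 20 at the C1' oxygen | CC(C)=CC[C@]12C[C@@H]3[C@@H](OC(=S)Oc4ccccc4)[C@H](C(C)(C)O)[C@](CC=C(C)C)(C1=O)C(=O)[C@](C(=O)c1ccccc1)(C2=O)C3(C)C | intermediate
22 | (1R,3R,5S,7S,2'S)-1-benzoyl-2'-(2-hydroxypropan-2-yl)-8,8-dimethyl-3,5-diprenylhomoadamantane-2,4,9-trione | CC(C)=CC[C@]12C[C@@H]3C[C@H](C(C)(C)O)[C@](CC=C(C)C)(C1=O)C(=O)[C@](C(=O)c1ccccc1)(C2=O)C3(C)C | intermediate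
23 | (1R,3R,5S,7S,2'R)-1-benzoyl-8,8-dimethyl-3,5-diprenyl-2'-(prop-1-en-2-yl)homoadamantane-2,4,9-trione | CC(C)=CC[C@]12C[C@@H]3C[C@H](C(C)=C)[C@](CC=C(C)C)(C1=O)C(=O)[C@](C(=O)c1ccccc1)(C2=O)C3(C)C | intermediate
24 | (1R,3R,5S,7S,2'S,2''S)-triethylsilyl peroxide of the target (1,2-dioxepane C3–C2'–C3'–O–O–C2''–C1''; Et3SiOO on C3'') | CC(C)=CC[C@]12C[C@@H]3C[C@@H]4C(C)(C)OO[C@H](C(C)(C)OO[Si](CC)(CC)CC)C[C@@]4(C1=O)C(=O)[C@](C(=O)c1ccccc1)(C2=O)C3(C)C | intermediate
25 | CNP0215795.1, (1R,3R,5S,7S,2'S,2''S)-hydroperoxide | CC(C)=CC[C@]12C[C@@H]3C[C@@H]4C(C)(C)OO[C@H](C(C)(C)OO)C[C@@]4(C1=O)C(=O)[C@](C(=O)c1ccccc1)(C2=O)C3(C)C | target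

## Step count and weak points

Total: 16 steps. Longest linear sequence: 12 steps (steps 5 to 16, from prenal 9).

**Step 10 (key step).** Three processes are most likely to spoil it.
- Conjugate addition of the second prenyl-bearing carbon C3 to C8 in place of C1, followed by cage closure through the benzoyl carbon. This is the kinetically normal regiochemistry of this substrate class and would give the regioisomeric cage.
- Failure of any carbon to add to the twisted tetrasubstituted enone, so that O-alkylation by the epoxide or retro-aldol loss of acetone from the lithium aldolate takes over.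
- Closure with the wrong cage handedness relative to C2'.

The fallback uses known reactions only; it sets out from 5 and 12 and returns at 19 by way of 18. The dilithio species 13 is formylated with DMF to 2-(hydroxymethyl)-3-methylbut-2-enal F1, which is brominated (CBr4, PPh3) to 2-(bromomethyl)-3-methylbut-2-enal F2. With LiN(SiMe3)2, 5 and F2 undergo the documented alkylative dearomatisation–annulation of the aldehyde series (C-allylation, conjugate addition of C1 to the far more reactive enal, aldol closure by C3) to the type A adamantane alcohol F3. Retro-aldol opening of F3 in the presence of the organocerium reagent from 2-methylprop-1-enylmagnesium bromide and CeCl3 gives the bicyclic allylic alcohol F4. VO(acac)2 and t-BuOOH epoxidise only its allylic alkene to the epoxy alcohol F5, and Dess–Martin oxidation gives 18, which LiN(SiMe3)2 alone closes to 19. The price is five more steps, a chiral ammonium phase-transfer catalyst in the annulation for absolute control, and C2' set by substrate control only, so that C2' epimers may have to be separated at 19.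

**Step 15.** The likely failures are reduction or silylation of the C3' peroxyl radical before it cyclises, competing hydrogen atom transfer to the prenyl alkenes, and poor facial selectivity at C2''. The fallback sets out from 23 and returns at 25. Hydroperoxysilylation at high silane concentration is stopped at the open C3' triethylsilyl peroxide F6, and methanolysis gives the tertiary hydroperoxide F7. The ring is then closed without any metal hydride by an initiator-driven peroxyl radical chain (di-tert-butyl hyponitrite, O2, benzene, 40 °C). In this chain the C3' peroxyl radical cyclises onto C2'', the C3'' radical takes up O2, and the new peroxyl radical abstracts hydrogen from F7, giving 25 directly.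

**Step 11.** The likely failure is slow exchange of the hindered tertiary hydroxyl onto boron, so that no hydride is delivered to the congested C1' ketone, or over-reduction if a stronger hydride is then tried. The fallback sets out from 19 and returns at 22, bypassing steps 11 to 13. Condensation with tosylhydrazide gives the C1' tosylhydrazone F8, and Caglioti-type reduction with catecholborane followed by NaOAc trihydrate gives the methylene compound 22.

**Step 8.** The likely failure is loss of selectivity between the two allylic hydroxyls, or bromide opening of the epoxide. The fallback sets out from 12 and returns at 16. It silylates 12 to the tert-butyldimethylsilyl ether F9, adds the derived vinyllithium to 8 to give alcohol F10, oxidises to the silyloxymethyl enone F11, removes the silyl group (Bu4NF, AcOH) to give the hydroxymethyl enone F12, and brominates the now single hydroxyl (CBr4, PPh3) to 16. This costs two more steps.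

## Further compounds

F1 | step 10 | 2-(hydroxymethyl)-3-methylbut-2-enal | CC(C)=C(CO)C=O
F2 | step 10 | 2-(bromomethyl)-3-methylbut-2-enal | CC(C)=C(CBr)C=O
F3 | step 10 | type A adamantane alcohol: 1-benzoyl-8,8-dimethyl-3,5-diprenyladamantane-2,4,9-trione with a CH(OH) bridge between C3 and C7 (carbinol configuration open) | CC(C)=CC[C@]12C[C@@H]3C(O)[C@](CC=C(C)C)(C1=O)C(=O)[C@](C(=O)c1ccccc1)(C2=O)C3(C)C
F4 | step 10 | (1R,5S,7S)-1-benzoyl-4-hydroxy-7-(1-hydroxy-3-methylbut-2-enyl)-8,8-dimethyl-3,5-diprenylbicyclo[3.3.1]non-3-ene-2,9-dione (carbinol epimers) | CC(C)=CC[C@]12C[C@H](C(O)C=C(C)C)C(C)(C)[C@@](C(=O)c3ccccc3)(C2=O)C(O)=C(CC=C(C)C)C1=O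
F5 | step 10 | epoxy alcohol from F4: 7-[(3,3-dimethyloxiran-2-yl)(hydroxy)methyl] analogue (side-chain centres by substrate control) | CC(C)=CC[C@]12C[C@H](C(O)C3OC3(C)C)C(C)(C)[C@@](C(=O)c3ccccc3)(C2=O)C(O)=C(CC=C(C)C)C1=O
F6 | step 15 | open C3' triethylsilyl peroxide of 23: 2'-[2-(triethylsilylperoxy)propan-2-yl] cage | CC(C)=CC[C@]12C[C@@H]3C[C@H](C(C)(C)OO[Si](CC)(CC)CC)[C@](CC=C(C)C)(C1=O)C(=O)[C@](C(=O)c1ccccc1)(C2=O)C3(C)C
F7 | step 15 | open C3' hydroperoxide: 2'-(2-hydroperoxypropan-2-yl) cage | CC(C)=CC[C@]12C[C@@H]3C[C@H](C(C)(C)OO)[C@](CC=C(C)C)(C1=O)C(=O)[C@](C(=O)c1ccccc1)(C2=O)C3(C)C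
F8 | step 11 | C1' tosylhydrazone of 19 | CC(C)=CC[C@]12C[C@@H]3C(=NNS(=O)(=O)c4ccc(C)cc4)[C@H](C(C)(C)O)[C@](CC=C(C)C)(C1=O)C(=O)[C@](C(=O)c1ccccc1)(C2=O)C3(C)C
F9 | step 8 | (2-bromo-3-methylbut-2-enyloxy)(tert-butyl)dimethylsilane | CC(C)=C(Br)CO[Si](C)(C)C(C)(C)C
F10 | step 8 | 2-[(tert-butyldimethylsilyloxy)methyl]-1-[(2S)-3,3-dimethyloxiran-2-yl]-3-methylbut-2-en-1-ol (carbinol epimers) | CC(C)=C(CO[Si](C)(C)C(C)(C)C)C(O)[C@@H]1OC1(C)C
F11 | step 8 | 2-[(tert-butyldimethylsilyloxy)methyl]-1-[(2R)-3,3-dimethyloxiran-2-yl]-3-methylbut-2-en-1-one | CC(C)=C(CO[Si](C)(C)C(C)(C)C)C(=O)[C@@H]1OC1(C)C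
F12 | step 8 | 1-[(2R)-3,3-dimethyloxiran-2-yl]-2-(hydroxymethyl)-3-methylbut-2-en-1-one | CC(C)=C(CO)C(=O)[C@@H]1OC1(C)C
A1 | alternative 1 | triethylsilyl peroxide of the target (identical with 24) | CC(C)=CC[C@]12C[C@@H]3C[C@@H]4C(C)(C)OO[C@H](C(C)(C)OO[Si](CC)(CC)CC)C[C@@]4(C1=O)C(=O)[C@](C(=O)c1ccccc1)(C2=O)C3(C)C
A2 | alternative 2 | homoadamantene methyl enone (C1'=C2' alkene, acetyl on C2') | CC(C)=CC[C@]12C[C@@H]3C=C(C(C)=O)[C@](CC=C(C)C)(C1=O)C(=O)[C@](C(=O)c1ccccc1)(C2=O)C3(C)C
A3 | alternative 2 | aldol precursor: 1-benzoyl-7-formyl-8,8-dimethyl-3-(2-oxopropyl)-3,5-diprenylbicyclo[3.3.1]nonane-2,4,9-trione (formyl axial, acetonyl on the C7 face) | CC(C)=CC[C@]12C[C@H](C=O)C(C)(C)[C@@](C(=O)c3ccccc3)(C2=O)C(=O)[C@](CC=C(C)C)(CC(C)=O)C1=O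
A4 | alternative 3 | homoadamantane trione with C3' acetate (acetate of 22) | CC(C)=CC[C@]12C[C@@H]3C[C@H](C(C)(C)OC(C)=O)[C@](CC=C(C)C)(C1=O)C(=O)[C@](C(=O)c1ccccc1)(C2=O)C3(C)C
A5 | alternative 3 | bicyclo[4.3.1]decane triketone enol with C7 isopropenyl group and C3' acetate | CC(C)=CC[C@]12C[C@@H](C(C)=C)C[C@H](C(C)(C)OC(C)=O)[C@](CC=C(C)C)(C1=O)C(=O)C(C(=O)c1ccccc1)=C2O
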